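## Retrosynthetic overview

1. The target is a 1-O-acyl-2-O-acetyl-sn-glycerol. It is cut at the ester into the bicyclic C20 acid and 3-O-(4-methoxybenzyl)-sn-glycerol (acylate the primary OH, acetylate, unmask).
2. The acid comes from a cis-fused octalone by one-carbon homologation at C1 (methylenation, hydroboration, oxidation with epimerisation to the equatorial C1 epimer).
3. The octalone comes from an acyclic 1,7,9-trien-3-one by an intramolecular Diels–Alder reaction. This forms the C4a–C8a bond between the two quaternary ring-fusion carbons together with C7–C8, so rings A and B close in the same step.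
4. Enabling feature: ring B (C4a, C5–C8, C8a) is a cyclohexene whose C5=C6 bond starts next to C4a, and C1 of ring A, next to C8a, can be a ketone. That is the retron of a 1,7,9-decatrien-3-one cycloaddition.
5. The trienone comes from ethyl acetoacetate: α-alkylation, dianion γ-alkylation with a chiral iodide (the only pre-set stereocentre, future C2), and (Z)-enol triflate/methyl coupling to fix the (E)-diene.

Key step: step 14

Remark: locants C1–C8a are those of the octahydronaphthalene core (C1 bears the carboxyl carbon; ring A = C1–C4, C4a, C8a; ring B = C4a, C5–C8, C8a). 5-Bromo-2-methylpent-2-ene, (S)-3-bromo-2-methylpropan-1-ol and (S)-solketal are assumed to be purchasable.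

## Route

Step 1
Reactants: 1 ethyl acetoacetate; 2 5-bromo-2-methylpent-2-ene
Product: 3 ethyl 2-acetyl-6-methylhept-5-enoate (racemic)
Conditions: NaOEt, EtOH, reflux
Reagents that add atoms: none
Why: Acetoacetic ester alkylation, in which the stabilised enolate displaces the primary homoallylic bromide at carbon; the new centre is lost again in step 5.

Step 2
Reactants: 4 (S)-3-bromo-2-methylpropan-1-ol
Product: 5 (S)-(3-bromo-2-methylpropoxy)(tert-butyl)dimethylsilane
Conditions: TBSCl, imidazole, CH2Cl2, 0 °C to rt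
Reagents that add atoms: tert-butyldimethylsilyl chloride, CC(C)(C)[Si](C)(C)Cl
Why: Standard silylation of a primary alcohol, which leaves the stereocentre untouched.

Step 3
Reactants: 5 (S)-silyl-protected bromide
Product: 6 (S)-tert-butyl(3-iodo-2-methylpropoxy)dimethylsilane
Conditions: NaI, acetone, reflux
Reagents that add atoms: sodium iodide, [Na+].[I-]
Why: Finkelstein halide exchange (SN2 at the primary carbon) driven by precipitation of NaBr, with the neighbouring stereocentre not involved.

Step 4
Reactants: 3 ethyl 2-acetyl-6-methylhept-5-enoate; 6 (S)-iodide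
Product: 8 ethyl (6R)-7-[(tert-butyldimethylsilyl)oxy]-6-methyl-2-(4-methylpent-3-en-1-yl)-3-oxoheptanoate (C2 epimers), via dilithium dianion 7 (not isolated)
Conditions: LiN(i-Pr)2 (2.2 equiv), THF, −78 to 0 °C; then 6, 0 °C to rt
Reagents that add atoms: none
Why: γ-Alkylation of a β-keto ester dianion, in which the second deprotonation occurs at the acetyl methyl and this more basic terminal carbanion attacks the primary iodide by SN2; the C6 centre is carried over unchanged from 6.

Step 5
Reactants: 8 γ-alkylated β-keto ester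
Product: 10 ethyl (2Z,6R)-7-[(tert-butyldimethylsilyl)oxy]-6-methyl-2-(4-methylpent-3-en-1-yl)-3-{[(trifluoromethyl)sulfonyl]oxy}hept-2-enoate, via sodium enolate 9 (not isolated)
Conditions: NaH, Et2O, 0 °C; then Tf2O, −78 to 0 °C
Reagents that add atoms: trifluoromethanesulfonic anhydride, O=S(=O)(OS(=O)(=O)C(F)(F)F)C(F)(F)F
Why: O-Sulfonylation of a β-keto ester enolate, in which sodium chelation between the enolate oxygen and the ester carbonyl should fix the (Z) geometry with the triflate cis to the ester.

Step 6
Reactants: 10 (Z)-enol triflate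
Product: 11 ethyl (2E,6R)-7-[(tert-butyldimethylsilyl)oxy]-3,6-dimethyl-2-(4-methylpent-3-en-1-yl)hept-2-enoate
Conditions: MeMgBr, Fe(acac)3 (5 mol %), THF/NMP, −30 °C
Reagents that add atoms: methylmagnesium bromide, C[Mg]Br
Why: Iron-catalysed Kumada-type cross-coupling of an enol triflate, which should replace the triflate by methyl with retention of geometry faster than the Grignard reagent attacks the ester at this temperature.

Step 7
Reactants: 11 (E)-enoate
Product: 12 (2E,6R)-7-[(tert-butyldimethylsilyl)oxy]-3,6-dimethyl-2-(4-methylpent-3-en-1-yl)hept-2-en-1-ol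
Conditions: i-Bu2AlH (2.5 equiv), CH2Cl2, −78 °C
Reagents that add atoms: none
Why: 1,2-Reduction of a conjugated ester to the allylic alcohol by an aluminium hydride, which leaves the silyl ether and the alkenes alone.

Step 8
Reactants: 12 allylic alcohol
Product: 13 (2E,6R)-7-[(tert-butyldimethylsilyl)oxy]-3,6-dimethyl-2-(4-methylpent-3-en-1-yl)hept-2-enal
Conditions: MnO2, CH2Cl2, rt
Reagents that add atoms: none
Why: Chemoselective allylic oxidation with MnO2 under neutral conditions that should not isomerise the tetrasubstituted enal.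

Step 9
Reactants: 13 enal
Product: 14 tert-butyl{[(2R,5E)-6-ethenyl-2,5,10-trimethylundeca-5,9-dien-1-yl]oxy}dimethylsilane
Conditions: Ph3PCH3Br, KOtBu, THF, 0 °C; then 13, −78 to 0 °C
Reagents that add atoms: methyltriphenylphosphonium bromide, C[P+](c1ccccc1)(c1ccccc1)c1ccccc1.[Br-]
Why: Wittig methylenation of the aldehyde, which builds the vinyl terminus of the diene without touching the existing tetrasubstituted double bond.

Step 10
Reactants: 14 silyl-protected diene
Product: 15 (2R,5E)-6-ethenyl-2,5,10-trimethylundeca-5,9-dien-1-ol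
Conditions: Bu4NF, THF, 0 °C to rt
Reagents that add atoms: none
Why: Fluoride-mediated desilylation, chosen because the acid-sensitive tetrasubstituted diene would not tolerate protic cleavage.

Step 11
Reactants: 15 dienol
Product: 16 (2R,5E)-6-ethenyl-2,5,10-trimethylundeca-5,9-dienal
Conditions: Dess–Martin periodinane, NaHCO3, CH2Cl2, 0 °C
Reagents that add atoms: none
Why: Buffered Dess–Martin oxidation, which should give the α-branched aldehyde without epimerisation at C2.

Step 12
Reactants: 16 aldehyde
Product: 17 (4R,7E)-8-ethenyl-2,4,7,12-trimethyltrideca-1,7,11-trien-3-ol (C3 epimers)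
Conditions: isopropenylmagnesium bromide, THF, −78 °C
Reagents that add atoms: isopropenylmagnesium bromide, C=C(C)[Mg]Br
Why: Grignard 1,2-addition to the aldehyde; the carbinol configuration is irrelevant because it is oxidised in the next step.

Step 13
Reactants: 17 trienol
Product: 18 (4R,7E)-8-ethenyl-2,4,7,12-trimethyltrideca-1,7,11-trien-3-one
Conditions: Dess–Martin periodinane, NaHCO3, CH2Cl2, 0 °C; used at once
Reagents that add atoms: none
Why: Dess–Martin oxidation of the allylic alcohol to the isopropenyl ketone under cold, neutral conditions that should preserve the α-stereocentre.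

Step 14
Reactants: 18 trienone
Product: 19 (2R,4aR,8aS)-2,4a,8a-trimethyl-5-(4-methylpent-3-en-1-yl)-3,4,4a,7,8,8a-hexahydronaphthalen-1(2H)-one
Conditions: Me2AlCl (0.3 equiv), CH2Cl2 (0.02 M), −78 to 0 °C
Reagents that add atoms: none
Why: Me2AlCl binds the C3 ketone of 18 and the activated isopropenyl ketone adds to the tethered diene in a concerted but strongly asynchronous [4+2] cycloaddition: the bond from the enone CH2 to the vinyl CH2 runs ahead, and the bond between the fully substituted C2 and C7 (the future C8a–C4a ring-fusion bond) closes from an aluminium-enolate/allyl-cation-like array. The closest known reaction type is the Lewis-acid-promoted type 1 intramolecular Diels–Alder reaction of 1,7,9-decatrien-3-ones, and the diene is the open-chain counterpart of the 2-vinylcyclohexenes with a fully substituted terminus that are known to give quaternary centres in cycloadditions. Ring A closes as a six-membered carbocycle through the C2–C7 bond along the four-atom, chair-like tether, and ring B closes as the cycloaddition cyclohexene through both new bonds, its C5=C6 double bond arising from the central diene bond. C4a and C8a should be set cis to each other by the endo orientation of the tether carbonyl under the diene, and their absolute sense by the existing (4R) methyl centre, which stays equatorial on the tether and so ends trans to the axial C8a methyl. The step needs endo over exo selectivity and one diene face: the Lewis-acid-bound in-chain carbonyl is relied on for the first, the (4R) centre for the second, and the (7E) geometry keeps the tether on the outside of the diene so that a reactive cisoid conformer is available.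

Step 15
Reactants: 19 cis-octalone
Product: 20 (2R,4aR,8aR)-2,4a,8a-trimethyl-1-methylidene-5-(4-methylpent-3-en-1-yl)-1,2,3,4,4a,7,8,8a-octahydronaphthalene
Conditions: Cp2TiMe2 (3 equiv), toluene, 70 °C, dark
Reagents that add atoms: dimethyltitanocene, C[Ti](C)(C1C=CC=C1)C1C=CC=C1
Why: Petasis methylenation, whose non-basic titanium methylidene olefinates hindered enolisable ketones without epimerising the adjacent C2 centre.

Step 16
Reactants: 20 exocyclic alkene
Product: 22 [(2R,4aR,8aR)-2,4a,8a-trimethyl-5-(4-methylpent-3-en-1-yl)-1,2,3,4,4a,7,8,8a-octahydronaphthalen-1-yl]methanol (C1 epimers), via B-alkyl-9-borabicyclononane 21 (not isolated)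
Conditions: 9-BBN, THF, 0 to 40 °C; then NaOH, H2O2, 0 °C to rt
Reagents that add atoms: hydrogen peroxide, OO
Why: Hydroboration–oxidation, in which 9-BBN should select the 1,1-disubstituted exocyclic alkene over the two trisubstituted ones and place boron on the terminal carbon; the C1 configuration formed here is corrected in step 17.

Step 17
Reactants: 22 primary alcohol
Product: 24 (1S,2R,4aR,8aR)-2,4a,8a-trimethyl-5-(4-methylpent-3-en-1-yl)-1,2,3,4,4a,7,8,8a-octahydronaphthalene-1-carbaldehyde, via C1-epimeric aldehyde mixture 23 (not isolated)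
Conditions: Dess–Martin periodinane, NaHCO3, CH2Cl2, 0 °C to rt; crude, then K2CO3, MeOH, rt
Reagents that add atoms: none
Why: Dess–Martin oxidation followed by base-mediated epimerisation through the enolate, where thermodynamic control should place the formyl group equatorial (trans to the C2 methyl, cis to the C8a methyl) because the other epimer suffers a 1,3-diaxial clash with C5.

Step 18
Reactants: 24 (1S)-aldehyde
Product: 25 (1S,2R,4aR,8aR)-2,4a,8a-trimethyl-5-(4-methylpent-3-en-1-yl)-1,2,3,4,4a,7,8,8a-octahydronaphthalene-1-carboxylic acid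
Conditions: NaClO2, NaH2PO4, 2-methylbut-2-ene, t-BuOH/H2O, 0 °C to rt
Reagents that add atoms: sodium chlorite, [Na+].[O-]Cl=O
Why: Pinnick oxidation, which converts the hindered aldehyde into the acid without epimerisation while the alkene scavenger protects the two trisubstituted double bonds from hypochlorous acid.

Step 19
Reactants: 26 (S)-(2,2-dimethyl-1,3-dioxolan-4-yl)methanol ((S)-solketal)
Product: 27 (S)-4-{[(4-methoxybenzyl)oxy]methyl}-2,2-dimethyl-1,3-dioxolane
Conditions: NaH, 4-methoxybenzyl chloride, Bu4NI (cat.), DMF, 0 °C to rt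
Reagents that add atoms: 4-methoxybenzyl chloride, COc1ccc(CCl)cc1
Why: Williamson ether synthesis on the free primary hydroxyl, with the stereocentre not involved.

Step 20
Reactants: 27 4-methoxybenzyl ether of solketal
Product: 28 (R)-3-[(4-methoxybenzyl)oxy]propane-1,2-diol (3-O-(4-methoxybenzyl)-sn-glycerol)
Conditions: AcOH/H2O (4:1), 40 °C
Reagents that add atoms: none
Why: Mild acid hydrolysis of the acetonide, which leaves the 4-methoxybenzyl ether in place; the descriptor changes by priority only.

Step 21
Reactants: 25 acid; 28 diol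
Product: 30 (2S)-2-hydroxy-3-[(4-methoxybenzyl)oxy]propyl (1S,2R,4aR,8aR)-2,4a,8a-trimethyl-5-(4-methylpent-3-en-1-yl)-1,2,3,4,4a,7,8,8a-octahydronaphthalene-1-carboxylate, via mixed anhydride 29 (not isolated)
Conditions: 2,4,6-trichlorobenzoyl chloride, Et3N, toluene, rt; then 28 (2 equiv), DMAP, 0 °C to rt
Reagents that add atoms: none
Why: Yamaguchi esterification, in which the hindered mixed anhydride should acylate the primary hydroxyl of the diol much faster than the secondary one.

Step 22
Reactants: 30 hydroxy ester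
Product: 31 (2S)-2-acetoxy-3-[(4-methoxybenzyl)oxy]propyl (1S,2R,4aR,8aR)-2,4a,8a-trimethyl-5-(4-methylpent-3-en-1-yl)-1,2,3,4,4a,7,8,8a-octahydronaphthalene-1-carboxylate
Conditions: Ac2O, pyridine, DMAP (cat.), CH2Cl2, 0 °C
Reagents that add atoms: acetic anhydride, CC(=O)OC(C)=O
Why: Standard O-acetylation of the remaining secondary hydroxyl, which at 0 °C should outpace any migration of the bulky terpenoid acyl group.

Step 23
Reactants: 31 protected diacylglycerol
Product: 32 (2S)-2-acetoxy-3-hydroxypropyl (1S,2R,4aR,8aR)-2,4a,8a-trimethyl-5-(4-methylpent-3-en-1-yl)-1,2,3,4,4a,7,8,8a-octahydronaphthalene-1-carboxylate (target)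
Conditions: DDQ, CH2Cl2/pH 7 phosphate buffer, 0 °C
Reagents that add atoms: none
Why: Oxidative cleavage of the 4-methoxybenzyl ether under neutral conditions, which frees the primary hydroxyl without the acid or base that would promote 1,2-acyl migration.

## Compound list

1 | ethyl acetoacetate | CCOC(=O)CC(C)=O | starting material
2 | 5-bromo-2-methylpent-2-ene | CC(C)=CCCBr | starting material
3 | ethyl 2-acetyl-6-methylhept-5-enoate (racemic) | CCOC(=O)C(CCC=C(C)C)C(C)=O | intermediate
4 | (S)-3-bromo-2-methylpropan-1-ol | OC[C@H](C)CBr | starting material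
5 | (S)-(3-bromo-2-methylpropoxy)(tert-butyl)dimethylsilane | CC(C)(C)[Si](C)(C)OC[C@H](C)CBr | intermediate
6 | (S)-tert-butyl(3-iodo-2-methylpropoxy)dimethylsilane | CC(C)(C)[Si](C)(C)OC[C@H](C)CI | intermediate
7 | dilithium dianion of 3 | [Li+].[Li+].[CH2-]C([O-])=C(CCC=C(C)C)C(=O)OCC | intermediate (not isolated)
8 | ethyl (6R)-7-[(tert-butyldimethylsilyl)oxy]-6-methyl-2-(4-methylpent-3-en-1-yl)-3-oxoheptanoate (C2 epimers) | CC(C)(C)[Si](C)(C)OC[C@H](C)CCC(=O)C(CCC=C(C)C)C(=O)OCC | intermediate
9 | chelated sodium (Z)-enolate of 8 | [Na+].CC(C)(C)[Si](C)(C)OC[C@H](C)CC/C([O-])=C(/C(=O)OCC)CCC=C(C)C | intermediate (not isolated)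
10 | ethyl (2Z,6R)-7-[(tert-butyldimethylsilyl)oxy]-6-methyl-2-(4-methylpent-3-en-1-yl)-3-{[(trifluoromethyl)sulfonyl]oxy}hept-2-enoate | CC(C)(C)[Si](C)(C)OC[C@H](C)CC/C(OS(=O)(=O)C(F)(F)F)=C(/C(=O)OCC)CCC=C(C)C | intermediate
11 | ethyl (2E,6R)-7-[(tert-butyldimethylsilyl)oxy]-3,6-dimethyl-2-(4-methylpent-3-en-1-yl)hept-2-enoate | CC(C)(C)[Si](C)(C)OC[C@H](C)CC/C(C)=C(/C(=O)OCC)CCC=C(C)C | intermediate
12 | (2E,6R)-7-[(tert-butyldimethylsilyl)oxy]-3,6-dimethyl-2-(4-methylpent-3-en-1-yl)hept-2-en-1-ol | CC(C)(C)[Si](C)(C)OC[C@H](C)CC/C(C)=C(/CO)CCC=C(C)C | intermediate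
13 | (2E,6R)-7-[(tert-butyldimethylsilyl)oxy]-3,6-dimethyl-2-(4-methylpent-3-en-1-yl)hept-2-enal | CC(C)(C)[Si](C)(C)OC[C@H](C)CC/C(C)=C(/C=O)CCC=C(C)C | intermediate
14 | tert-butyl{[(2R,5E)-6-ethenyl-2,5,10-trimethylundeca-5,9-dien-1-yl]oxy}dimethylsilane | CC(C)(C)[Si](C)(C)OC[C@H](C)CC/C(C)=C(/C=C)CCC=C(C)C | intermediate
15 | (2R,5E)-6-ethenyl-2,5,10-trimethylundeca-5,9-dien-1-ol | OC[C@H](C)CC/C(C)=C(/C=C)CCC=C(C)C | intermediate
16 | (2R,5E)-6-ethenyl-2,5,10-trimethylundeca-5,9-dienal | O=C[C@H](C)CC/C(C)=C(/C=C)CCC=C(C)C | intermediate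
17 | (4R,7E)-8-ethenyl-2,4,7,12-trimethyltrideca-1,7,11-trien-3-ol (C3 epimers) | C=C(C)C(O)[C@H](C)CC/C(C)=C(/C=C)CCC=C(C)C | intermediate
18 | (4R,7E)-8-ethenyl-2,4,7,12-trimethyltrideca-1,7,11-trien-3-one | C=C(C)C(=O)[C@H](C)CC/C(C)=C(/C=C)CCC=C(C)C | intermediate
19 | (2R,4aR,8aS)-2,4a,8a-trimethyl-5-(4-methylpent-3-en-1-yl)-3,4,4a,7,8,8a-hexahydronaphthalen-1(2H)-one (cis-fused, angular methyls cis, C2 methyl trans to them) | O=C1[C@H](C)CC[C@]2(C)C(CCC=C(C)C)=CCC[C@]12C | intermediate
20 | (2R,4aR,8aR)-2,4a,8a-trimethyl-1-methylidene-5-(4-methylpent-3-en-1-yl)-1,2,3,4,4a,7,8,8a-octahydronaphthalene | C=C1[C@H](C)CC[C@]2(C)C(CCC=C(C)C)=CCC[C@]12C | intermediate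
21 | B-alkyl-9-borabicyclo[3.3.1]nonane from 20 (C1 epimers) | B1(CC3[C@H](C)CC[C@]4(C)C(CCC=C(C)C)=CCC[C@]34C)C2CCCC1CCC2 | intermediate (not isolated)
22 | [(2R,4aR,8aR)-2,4a,8a-trimethyl-5-(4-methylpent-3-en-1-yl)-1,2,3,4,4a,7,8,8a-octahydronaphthalen-1-yl]methanol (C1 epimers) | OCC1[C@H](C)CC[C@]2(C)C(CCC=C(C)C)=CCC[C@]12C | intermediate
23 | (2R,4aR,8aR)-2,4a,8a-trimethyl-5-(4-methylpent-3-en-1-yl)-1,2,3,4,4a,7,8,8a-octahydronaphthalene-1-carbaldehyde (C1 epimers) | O=CC1[C@H](C)CC[C@]2(C)C(CCC=C(C)C)=CCC[C@]12C | intermediate (not isolated)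
24 | (1S,2R,4aR,8aR)-2,4a,8a-trimethyl-5-(4-methylpent-3-en-1-yl)-1,2,3,4,4a,7,8,8a-octahydronaphthalene-1-carbaldehyde | O=C[C@H]1[C@H](C)CC[C@]2(C)C(CCC=C(C)C)=CCC[C@]12C | intermediate
25 | (1S,2R,4aR,8aR)-2,4a,8a-trimethyl-5-(4-methylpent-3-en-1-yl)-1,2,3,4,4a,7,8,8a-octahydronaphthalene-1-carboxylic acid | OC(=O)[C@H]1[C@H](C)CC[C@]2(C)C(CCC=C(C)C)=CCC[C@]12C | intermediate
26 | (S)-(2,2-dimethyl-1,3-dioxolan-4-yl)methanol | CC1(C)OC[C@H](CO)O1 | starting material
27 | (S)-4-{[(4-methoxybenzyl)oxy]methyl}-2,2-dimethyl-1,3-dioxolane | CC1(C)OC[C@H](COCc2ccc(OC)cc2)O1 | intermediate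
28 | (R)-3-[(4-methoxybenzyl)oxy]propane-1,2-diol | OC[C@H](COCc1ccc(OC)cc1)O | intermediate
29 | mixed anhydride of 25 with 2,4,6-trichlorobenzoic acid | O=C(OC(=O)c1c(Cl)cc(Cl)cc1Cl)[C@H]1[C@H](C)CC[C@]2(C)C(CCC=C(C)C)=CCC[C@]12C | intermediate (not isolated)
30 | (2S)-2-hydroxy-3-[(4-methoxybenzyl)oxy]propyl ester of 25 | O[C@@H](COCc1ccc(OC)cc1)COC(=O)[C@H]1[C@H](C)CC[C@]2(C)C(CCC=C(C)C)=CCC[C@]12C | intermediate
31 | (2S)-2-acetoxy-3-[(4-methoxybenzyl)oxy]propyl ester of 25 | CC(=O)O[C@@H](COCc1ccc(OC)cc1)COC(=O)[C@H]1[C@H](C)CC[C@]2(C)C(CCC=C(C)C)=CCC[C@]12C | intermediate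
32 | (2S)-2-acetoxy-3-hydroxypropyl (1S,2R,4aR,8aR)-2,4a,8a-trimethyl-5-(4-methylpent-3-en-1-yl)-1,2,3,4,4a,7,8,8a-octahydronaphthalene-1-carboxylate | CC(=O)O[C@@H](CO)COC(=O)[C@H]1[C@H](C)CC[C@]2(C)C(CCC=C(C)C)=CCC[C@]12C | target

## Step count and risks

Total step count: 23. Longest linear sequence: 20 steps (steps 2–18 and 21–23).

Steps most likely to fail:

1. Step 14 (key step). What may go wrong: too small a preference for the endo arrangement of the α-methyl enone, so that trans-fused adduct forms beside the cis-fused one, or acid-induced ionisation of the electron-rich diene before it cyclises. Fallback: an ionic Diels–Alder reaction through a temporary ketal. It sets out from 18. Treatment with 1,2-bis(trimethylsilyloxy)ethane and catalytic Me3SiOTf in CH2Cl2 at −78 °C should convert the enone in the flask into the O-[2-(trimethylsilyloxy)ethyl] alkoxyallyl cation F1. This cationic dienophile should cyclise at −78 °C, where endo preference is largest, and the pendant silyl ether then closes onto the new oxocarbenium ion to give the ethylene ketal of the cis-fused octalone F2. Hydrolysis of F2 with PPTS in wet acetone comes back to the route at 19.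

2. Step 4. What may go wrong: slow SN2 displacement at the β-branched iodide by the hindered, aggregated dianion of the α-substituted keto ester, with E2 elimination of 6 and proton transfer taking over. Fallback: reverse the order of the two alkylations. It sets out from 1. Deprotonation with NaH and then n-BuLi (THF, 0 °C) gives the more reactive sodium lithium dianion of ethyl acetoacetate F3, which is alkylated with 6 to give ethyl (6R)-7-[(tert-butyldimethylsilyl)oxy]-6-methyl-3-oxoheptanoate F4. Ordinary acetoacetic ester alkylation of F4 with bromide 2 (K2CO3, NaI, acetone, reflux) comes back to the route at 8.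

3. Step 15. What may go wrong: failure of the bulky titanium methylidene to reach the carbonyl flanked by the quaternary C8a and the methyl-bearing C2, or, one step later, of the borane to reach the resulting alkene. Fallback: epoxide homologation. It sets out from 19. Corey–Chaykovsky reaction with dimethylsulfonium methylide (Me3SI, KN(SiMe3)2, THF, −10 to 0 °C) gives the spiro-epoxide of 19 F5. Meinwald rearrangement of F5 (BF3·OEt2, CH2Cl2, −78 °C; hydride shift to the tertiary cation) comes back to the route at 23, which is epimerised as in the second stage of step 17 to 24.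

## Further compounds

F1 | step 14 | O-[2-(trimethylsilyloxy)ethyl] alkoxyallyl cation (oxocarbenium triflate) of 18 | C=C(C)C(=[O+]CCO[Si](C)(C)C)[C@H](C)CC/C(C)=C(/C=C)CCC=C(C)C.[O-]S(=O)(=O)C(F)(F)F
F2 | step 14 | ethylene ketal of 19 (spiro-1,3-dioxolane at C1, configuration as in 19) | C12(OCCO1)[C@H](C)CC[C@]3(C)C(CCC=C(C)C)=CCC[C@]23C
F3 | step 4 | sodium lithium dianion of ethyl acetoacetate | [Na+].[Li+].[CH2-]C([O-])=CC(=O)OCC
F4 | step 4 | ethyl (6R)-7-[(tert-butyldimethylsilyl)oxy]-6-methyl-3-oxoheptanoate | CC(C)(C)[Si](C)(C)OC[C@H](C)CCC(=O)CC(=O)OCC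
F5 | step 15 | spiro-epoxide of 19 (oxirane spiro-fused at C1, C1 epimers) | C1OC12[C@H](C)CC[C@]3(C)C(CCC=C(C)C)=CCC[C@]23C
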